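**Strategy.** The cage is cut at C13–C14 of the cyclohexane, the last ring to be closed (numbering listed below). The key step exploits the CH(CH3)–CH2 unit C13–C14 and the flagpole positions C12/C15 of the boat tetrahydropyran in the 2-oxabicyclo[2.2.2]octane: a C14 radical (from CH2Br on C15) adds 6-exo to a vinyl group on C12, whose terminus becomes the C13 methyl. One operation closes the carbocycle and sets C13. Its precursor, a 2-oxabicyclo[3.2.1]octane fused to the lactone and the eight-membered ring, comes from a cyclopentanone: a De Mayo photocycloaddition–retro-aldol builds lactone and eight-membered ring together, and a vinyl epoxide opening builds the oxygen bridge.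

Key step: step 19

Remarks on the chemistry (assumptions):
- Numbering used for all compounds: C1 lactone carbonyl; C2=C3(OH) enol; C4 and C6 methyl-bearing carbons; C5 methylene; C7 ketone; C8, C9, C10 cyclopentane carbons; C11 carbinol; C12 ether carbon (methyl); C13 methyl-bearing carbon; C14 methylene; C15 carbon bearing the lactone oxygen; C16 carbon bearing the ether oxygen and bonded to C2, C8 and C15.
- 2,4-Dimethylglutaric anhydride is taken in its commercial meso (cis) form. Compounds 8–10 are racemic (one enantiomer drawn); both enantiomers converge on the meso triketone 11.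
- Enols of 11, 24 and 25 are drawn in one tautomeric form. "ent-Shi ketone" is the enantiomer (L-fructose series) of the D-fructose-derived epoxidation ketone.

**Route**

Step 1
Reactants: 1 prop-2-yn-1-ol
Product: 3 (Z)-3-iodo-2-methylprop-2-en-1-ol, via alkenylmagnesium alkoxide 2 (not isolated)
Conditions: MeMgBr (2.3 equiv), CuI (10 mol%), THF/Et2O, −10 °C to rt; then I2, −78 °C to 0 °C
Reagents that add atoms: methylmagnesium bromide (C[Mg]Br); iodine (II)
Why: CuI-catalysed anti-carbomagnesiation of the propargylic alkoxide (Duboudin reaction) puts methyl on C2 and magnesium on C3 in a chelate with the alkoxide, and iodinolysis with retention should give the (Z)-iodide in which iodine and CH2OH are cis.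

Step 2
Reactants: 3 (Z)-3-iodo-2-methylprop-2-en-1-ol
Product: 4 (Z)-3-iodo-2-methylprop-2-enal
Conditions: MnO2 (excess), CH2Cl2, rt, dark
Reagents that add atoms: none
Why: Allylic oxidation on MnO2 is neutral and heterogeneous, so the (Z)-β-iodo enal should form without isomerisation.

Step 3
Reactants: 4 (Z)-3-iodo-2-methylprop-2-enal
Product: 5 (Z)-1-iodo-2-methylbuta-1,3-diene
Conditions: Ph3PCH3Br, KN(SiMe3)2, THF, −78 °C to 0 °C; volatile diene kept as a pentane/Et2O solution
Reagents that add atoms: methyltriphenylphosphonium bromide (C[P+](c1ccccc1)(c1ccccc1)c1ccccc1.[Br-])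
Why: Wittig methylenation of the aldehyde with the unstabilised ylide leaves the trisubstituted iodoalkene geometry untouched.

Step 4
Reactants: 6 meso-2,4-dimethylglutaric anhydride; 7 mono-tert-butyl malonate
Product: 9 rac-(2R,4S)-7-tert-butoxy-2,4-dimethyl-5,7-dioxoheptanoic acid, via acylmalonic acid 8 (not isolated)
Conditions: 7, i-PrMgCl (2.0 equiv), THF, 0 °C; then 6, 0 °C to rt; then 1 M HCl, 40 °C
Reagents that add atoms: none
Why: Masamune-type C-acylation of the magnesium malonate half-ester by the cyclic anhydride followed by decarboxylation gives the β-keto ester acid; the achiral nucleophile opens the meso anhydride to a racemate, which does not matter because step 5 regenerates a meso ring.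

Step 5
Reactants: 9 rac-(2R,4S)-7-tert-butoxy-2,4-dimethyl-5,7-dioxoheptanoic acid
Product: 11 tert-butyl (3R,5S)-2-hydroxy-3,5-dimethyl-6-oxocyclohex-1-ene-1-carboxylate, via acyl imidazolide 10 (not isolated)
Conditions: CDI, THF, rt; then MgCl2, Et3N, MeCN, rt; dilute acid work-up
Reagents that add atoms: none
Why: Soft enolisation of the β-keto ester (MgCl2/Et3N) and intramolecular C-acylation by the acyl imidazolide (Claisen-type six-ring closure) should give the enolised 2-carboxy-1,3-dione with the two methyl groups cis, the diequatorial and thermodynamically preferred arrangement.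

Step 6
Reactants: 12 cyclopent-2-en-1-one
Product: 13 2-(hydroxymethyl)cyclopent-2-en-1-one
Conditions: aq. HCHO (37%), imidazole (10 mol%), THF/H2O, rt
Reagents that add atoms: formaldehyde (C=O)
Why: Morita–Baylis–Hillman hydroxymethylation of the cyclic enone at its α-carbon installs C14 with its oxygen.

Step 7
Reactants: 13 2-(hydroxymethyl)cyclopent-2-en-1-one
Product: 14 2-[(tert-butyldimethylsilyloxy)methyl]cyclopent-2-en-1-one
Conditions: TBSCl, imidazole, CH2Cl2, 0 °C to rt
Reagents that add atoms: tert-butyldimethylsilyl chloride (CC(C)(C)[Si](C)(C)Cl)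
Why: Standard silylation protects the primary alcohol through the oxidation at C16.

Step 8
Reactants: 14 2-[(tert-butyldimethylsilyloxy)methyl]cyclopent-2-en-1-one
Product: 15 (R)-2-[(tert-butyldimethylsilyloxy)methyl]cyclopent-2-en-1-ol
Conditions: (S)-2-methyl-CBS-oxazaborolidine (10 mol%), BH3·SMe2, THF, −20 °C
Reagents that add atoms: none
Why: Corey–Bakshi–Shibata reduction, in which the α-substituted alkene arm acts as the large group, should deliver hydride to one face and set the temporary C16 carbinol as R, the source of all absolute configuration on the main line.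

Step 9
Reactants: 15 (R)-2-[(tert-butyldimethylsilyloxy)methyl]cyclopent-2-en-1-ol
Product: 16 (1R,2R,5S)-1-[(tert-butyldimethylsilyloxy)methyl]-6-oxabicyclo[3.1.0]hexan-2-ol
Conditions: VO(acac)2 (3 mol%), t-BuOOH, CH2Cl2, 0 °C to rt
Reagents that add atoms: tert-butyl hydroperoxide (CC(C)(C)OO)
Why: Hydroxyl-directed epoxidation of the cyclic allylic alcohol places the epoxide oxygen syn to the C16 hydroxyl, which fixes the future lactone oxygen on C15.

Step 10
Reactants: 16 (1R,2R,5S)-1-[(tert-butyldimethylsilyloxy)methyl]-6-oxabicyclo[3.1.0]hexan-2-ol; 5 (Z)-1-iodo-2-methylbuta-1,3-diene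
Product: 18 (1R,2R,3S)-2-[(tert-butyldimethylsilyloxy)methyl]-3-[(1Z)-2-methylbuta-1,3-dien-1-yl]cyclopentane-1,2-diol, via dienylmagnesium chloride 17 (not isolated)
Conditions: 5, i-PrMgCl·LiCl, THF, 0 °C; 16 pretreated with MeMgCl (1.0 equiv); then CuI (10 mol%), THF, −30 °C to rt
Reagents that add atoms: none
Why: Iodine–magnesium exchange with retention and CuI-catalysed SN2 opening of the epoxide at the less substituted carbon C10 with inversion should place the (Z)-dienyl group trans to the tertiary C15 hydroxyl and cis to C14.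

Step 11
Reactants: 18 (1R,2R,3S)-2-[(tert-butyldimethylsilyloxy)methyl]-3-[(1Z)-2-methylbuta-1,3-dien-1-yl]cyclopentane-1,2-diol
Product: 19 (2R,3S)-2-[(tert-butyldimethylsilyloxy)methyl]-2-hydroxy-3-[(1Z)-2-methylbuta-1,3-dien-1-yl]cyclopentan-1-one
Conditions: Dess–Martin periodinane, NaHCO3, CH2Cl2, 0 °C to rt
Reagents that add atoms: none
Why: Dess–Martin oxidation converts the secondary C16 alcohol into the ketone and leaves the tertiary alcohol and the diene untouched.

Step 12
Reactants: 19 (2R,3S)-2-[(tert-butyldimethylsilyloxy)methyl]-2-hydroxy-3-[(1Z)-2-methylbuta-1,3-dien-1-yl]cyclopentan-1-one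
Product: 20 (2R,3S)-2-hydroxy-2-(hydroxymethyl)-3-[(1Z)-2-methylbuta-1,3-dien-1-yl]cyclopentan-1-one
Conditions: HF·pyridine, pyridine, THF, 0 °C to rt
Reagents that add atoms: none
Why: Fluoride-mediated desilylation under weakly acidic conditions frees the primary alcohol without the base-induced retro-aldol loss of formaldehyde that a β-hydroxy ketone would risk.

Step 13
Reactants: 20 (2R,3S)-2-hydroxy-2-(hydroxymethyl)-3-[(1Z)-2-methylbuta-1,3-dien-1-yl]cyclopentan-1-one
Product: 22 (2S,3S)-2-(bromomethyl)-2-hydroxy-3-[(1Z)-2-methylbuta-1,3-dien-1-yl]cyclopentan-1-one, via primary triflate 21 (not isolated)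
Conditions: Tf2O (1.05 equiv), 2,6-lutidine, CH2Cl2, −78 °C; then n-Bu4NBr, −78 °C to rt
Reagents that add atoms: tetrabutylammonium bromide (CCCC[N+](CCCC)(CCCC)CCCC.[Br-])
Why: Selective triflation of the primary hydroxyl and SN2 displacement by bromide (the triflate compensates for the neopentyl-type position) installs the radical precursor while no base is present to close the bromohydrin to an epoxide.

Step 14
Reactants: 22 (2S,3S)-2-(bromomethyl)-2-hydroxy-3-[(1Z)-2-methylbuta-1,3-dien-1-yl]cyclopentan-1-one; 11 tert-butyl (3R,5S)-2-hydroxy-3,5-dimethyl-6-oxocyclohex-1-ene-1-carboxylate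
Product: 24 (1S,2S)-1-(bromomethyl)-2-[(1Z)-2-methylbuta-1,3-dien-1-yl]-5-oxocyclopentyl (3R,5S)-2-hydroxy-3,5-dimethyl-6-oxocyclohex-1-ene-1-carboxylate, via acylketene 23 (not isolated)
Conditions: PhMe, 110 °C, 4 Å molecular sieves, t-BuOH distilled off
Reagents that add atoms: none
Why: Thermal loss of tert-butanol from the enolised β-keto tert-butyl ester gives the α-oxoketene, which should acylate even the hindered tertiary alcohol (acylketene transacylation) and so attaches C1 to the C15 oxygen under neutral conditions.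

Step 15
Reactants: 24 triketone ester of step 14
Product: 25 (1S,2S)-1-(bromomethyl)-2-[(2S,3R)-3-ethenyl-3-methyloxiran-2-yl]-5-oxocyclopentyl (3R,5S)-2-hydroxy-3,5-dimethyl-6-oxocyclohex-1-ene-1-carboxylate
Conditions: ent-Shi ketone (30 mol%), KHSO5 (Oxone), K2CO3, n-Bu4NHSO4, MeCN/dimethoxymethane/aq. Na2B4O7 buffer, 0 °C
Reagents that add atoms: potassium peroxymonosulfate ([K+].[O-]S(=O)(=O)OO)
Why: Shi epoxidation should select the electron-rich trisubstituted alkene of the diene, transfer oxygen stereospecifically so that C10 and vinyl stay cis, and set C11 (S) and C12 (R) under reagent control through the spiro transition state, while the triketone sits as its unreactive delocalised enolate.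

Step 16
Reactants: 25 vinyl epoxide of step 15
Product: 26 (1S,5S)-1-(bromomethyl)-5-[(2S,3R)-3-ethenyl-3-methyloxiran-2-yl]-2-(triethylsilyloxy)cyclopent-2-en-1-yl (3R,5S)-3,5-dimethyl-6-oxo-2-(trimethylsilyloxy)cyclohex-1-ene-1-carboxylate
Conditions: TMSCl, Et3N, THF, 0 °C; then LiN(SiMe3)2 (1.2 equiv), TESCl (1.3 equiv), −78 °C; non-aqueous work-up
Reagents that add atoms: chlorotrimethylsilane (C[Si](C)(C)Cl); chlorotriethylsilane (CC[Si](Cl)(CC)CC)
Why: The acidic triketone enol is capped as its TMS ether and kinetic enolisation of the C16 ketone, possible only toward C8, is trapped as the TES enol ether, which gives both partners of the cycloaddition and removes every acidic proton from the epoxide-bearing substrate.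

Step 17
Reactants: 26 bis(silyl enol ether) of step 16
Product: 29 C16 triethylsilyl ether of the cis-fused lactone–cyclooctanedione (β-keto lactone enol; vinyl epoxide on C10; CH2Br on C15), via cyclobutane photoadduct 27 (not isolated), via cyclobutanol 28 (not isolated)
Conditions: hν (medium-pressure Hg lamp, Pyrex, λ > 300 nm), degassed MeCN (5 mM), 0 °C; then K2CO3 (0.1 equiv), MeOH, 0 °C
Reagents that add atoms: none
Why: In this intramolecular De Mayo reaction the excited β-silyloxy enone adds to the tethered silyl enol ether through a five-membered tether (rule of five) on the cyclopentene face that carries the ester oxygen, which sets C16 and C8; bond formation anti to the pseudoaxial C6–H of the cis-dimethyl dione decides that this carbonyl becomes C7 (hence 4S,6R); and methanolysis of the labile tertiary TMS ether releases the cyclobutanolate, whose retro-aldol cleavage of C2–C7 expands the six-membered dione to the eight-membered ring while the TES ether keeps the C16 oxygen from fragmenting.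

Step 18
Reactants: 29 C16 triethylsilyl ether of step 17
Product: 31 bromide (4S,6R,8R,10S,11S,12S,15S,16R) lacking only the C13–C14 bond (C15 bears CH2Br; C12 bears CH3 and CH=CH2; 2-oxabicyclo[3.2.1]octane), via tertiary alcohol 30 (not isolated)
Conditions: CSA (0.3 equiv), CH2Cl2 containing H2O (2 equiv), 0 °C to rt
Reagents that add atoms: none
Why: Acid frees (or directly engages) the C16 oxygen, which should open the protonated vinyl epoxide in the 6-endo mode at the tertiary allylic carbon C12 with inversion (vinyl-epoxide cyclisation of the Nicolaou type), closing the oxygen bridge with the C11 hydroxyl anti to the new ether bond and the vinyl group on the face of the C15 bromomethyl group.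

Step 19
Reactants: 31 bromide of step 18
Product: 32 abyssomicin N
Conditions: (Me3Si)3SiH (1.5 equiv), AIBN (0.2 equiv), PhH (2 mM), 80 °C, syringe-pump addition
Reagents that add atoms: none
Why: The silyl radical abstracts bromine from C14, the primary C14 radical on C15 adds to the internal carbon C13 of the vinyl group on C12, and the new primary radical takes hydrogen from the silane, so the former CH2 terminus becomes the C13 methyl. The closest known reaction is the tin- or silicon-hydride-mediated 6-exo-trig cyclisation of hept-6-enyl radicals, including closures of bicyclo[2.2.2]octanes through a boat. The cyclohexane C10–C11–C12–C13–C14–C15 closes in the 6-exo-trig mode at C13–C14, which turns the 2-oxabicyclo[3.2.1]octane into the 2-oxabicyclo[2.2.2]octane. C13 is set by the rotamer of the vinyl group in the transition state: its CH2 terminus should turn toward the ether oxygen and away from the C11 hydroxyl on the other flank, so the methyl ends syn to the oxygen bridge (13S). Cyclisation must outrun hydrogen transfer to C14 and the 1,2-acyloxy shift of the β-acyloxy radical; the quaternary C12 (methyl and vinyl) should force the tetrahydropyran into a boat in which vinyl and CH2 radical are flagpole neighbours, slow addition keeps the weak hydrogen donor dilute, and 7-endo attack would give a strained bicyclo[3.2.2]nonane.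

**Compound list**

1 | prop-2-yn-1-ol | C#CCO | starting material
2 | bromomagnesium (Z)-3-(bromomagnesio)-2-methylprop-2-en-1-olate | Br[Mg]/C=C(C)\CO[Mg]Br | intermediate (not isolated)
3 | (Z)-3-iodo-2-methylprop-2-en-1-ol | I/C=C(C)\CO | intermediate
4 | (Z)-3-iodo-2-methylprop-2-enal | I/C=C(C)\C=O | intermediate
5 | (Z)-1-iodo-2-methylbuta-1,3-diene | I/C=C(C)\C=C | intermediate
6 | meso-2,4-dimethylglutaric anhydride, (3R,5S)-3,5-dimethyloxane-2,6-dione | C[C@@H]1C[C@H](C)C(=O)OC1=O | starting material
7 | mono-tert-butyl malonate | OC(=O)CC(=O)OC(C)(C)C | starting material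
8 | 2-(tert-butoxycarbonyl)-4,6-dimethyl-3-oxoheptanedioic acid (acylmalonic acid, racemic) | OC(=O)[C@H](C)C[C@H](C)C(=O)C(C(O)=O)C(=O)OC(C)(C)C | intermediate (not isolated)
9 | rac-(2R,4S)-7-tert-butoxy-2,4-dimethyl-5,7-dioxoheptanoic acid | OC(=O)[C@H](C)C[C@H](C)C(=O)CC(=O)OC(C)(C)C | intermediate
10 | acyl imidazolide of 9 | O=C(n1ccnc1)[C@H](C)C[C@H](C)C(=O)CC(=O)OC(C)(C)C | intermediate (not isolated)
11 | tert-butyl (3R,5S)-2-hydroxy-3,5-dimethyl-6-oxocyclohex-1-ene-1-carboxylate (enol of the meso cis-triketone ester) | C[C@@H]1C[C@H](C)C(=O)C(C(=O)OC(C)(C)C)=C1O | intermediate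
12 | cyclopent-2-en-1-one | O=C1CCC=C1 | starting material
13 | 2-(hydroxymethyl)cyclopent-2-en-1-one | O=C1CCC=C1CO | intermediate
14 | 2-[(tert-butyldimethylsilyloxy)methyl]cyclopent-2-en-1-one | O=C1CCC=C1CO[Si](C)(C)C(C)(C)C | intermediate
15 | (R)-2-[(tert-butyldimethylsilyloxy)methyl]cyclopent-2-en-1-ol | O[C@@H]1CCC=C1CO[Si](C)(C)C(C)(C)C | intermediate
16 | (1R,2R,5S)-1-[(tert-butyldimethylsilyloxy)methyl]-6-oxabicyclo[3.1.0]hexan-2-ol | O[C@@H]1CC[C@@H]2O[C@]12CO[Si](C)(C)C(C)(C)C | intermediate
17 | (Z)-(2-methylbuta-1,3-dien-1-yl)magnesium chloride | Cl[Mg]/C=C(C)\C=C | intermediate (not isolated)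
18 | (1R,2R,3S)-2-[(tert-butyldimethylsilyloxy)methyl]-3-[(1Z)-2-methylbuta-1,3-dien-1-yl]cyclopentane-1,2-diol | O[C@@H]1CC[C@@H](/C=C(C)\C=C)[C@@]1(O)CO[Si](C)(C)C(C)(C)C | intermediate
19 | (2R,3S)-2-[(tert-butyldimethylsilyloxy)methyl]-2-hydroxy-3-[(1Z)-2-methylbuta-1,3-dien-1-yl]cyclopentan-1-one | O=C1CC[C@@H](/C=C(C)\C=C)[C@@]1(O)CO[Si](C)(C)C(C)(C)C | intermediate
20 | (2R,3S)-2-hydroxy-2-(hydroxymethyl)-3-[(1Z)-2-methylbuta-1,3-dien-1-yl]cyclopentan-1-one | O=C1CC[C@@H](/C=C(C)\C=C)[C@@]1(O)CO | intermediate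
21 | primary trifluoromethanesulfonate of 20 | O=C1CC[C@@H](/C=C(C)\C=C)[C@@]1(O)COS(=O)(=O)C(F)(F)F | intermediate (not isolated)
22 | (2S,3S)-2-(bromomethyl)-2-hydroxy-3-[(1Z)-2-methylbuta-1,3-dien-1-yl]cyclopentan-1-one | O=C1CC[C@@H](/C=C(C)\C=C)[C@@]1(O)CBr | intermediate
23 | (4R,6S)-4,6-dimethyl-2-(oxomethylidene)cyclohexane-1,3-dione (acylketene) | C[C@@H]1C[C@H](C)C(=O)C(=C=O)C1=O | intermediate (not isolated)
24 | (1S,2S)-1-(bromomethyl)-2-[(1Z)-2-methylbuta-1,3-dien-1-yl]-5-oxocyclopentyl (3R,5S)-2-hydroxy-3,5-dimethyl-6-oxocyclohex-1-ene-1-carboxylate | C[C@@H]1C[C@H](C)C(=O)C(C(=O)O[C@@]2(CBr)[C@H](/C=C(C)\C=C)CCC2=O)=C1O | intermediate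
25 | (1S,2S)-1-(bromomethyl)-2-[(2S,3R)-3-ethenyl-3-methyloxiran-2-yl]-5-oxocyclopentyl (3R,5S)-2-hydroxy-3,5-dimethyl-6-oxocyclohex-1-ene-1-carboxylate | C[C@@H]1C[C@H](C)C(=O)C(C(=O)O[C@@]2(CBr)[C@H]([C@@H]3O[C@]3(C)C=C)CCC2=O)=C1O | intermediate
26 | (1S,5S)-1-(bromomethyl)-5-[(2S,3R)-3-ethenyl-3-methyloxiran-2-yl]-2-(triethylsilyloxy)cyclopent-2-en-1-yl (3R,5S)-3,5-dimethyl-6-oxo-2-(trimethylsilyloxy)cyclohex-1-ene-1-carboxylate | C[C@@H]1C[C@H](C)C(=O)C(C(=O)O[C@@]2(CBr)[C@H]([C@@H]3O[C@]3(C)C=C)CC=C2O[Si](CC)(CC)CC)=C1O[Si](C)(C)C | intermediate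
27 | cyclobutane photoadduct (C2–C16 and C7–C8 bonds; C7–OSiMe3; C16–OSiEt3; lactone, cyclobutane and cyclopentane all cis-fused around C16) | C[C@@H]1C[C@H](C)C(=O)[C@]23C(=O)O[C@@]4(CBr)[C@H]([C@@H]5O[C@]5(C)C=C)C[C@H]([C@@]24O[Si](CC)(CC)CC)[C@]13O[Si](C)(C)C | intermediate (not isolated)
28 | cyclobutanol from 27 (free C7–OH; C16–OSiEt3) | C[C@@H]1C[C@H](C)C(=O)[C@]23C(=O)O[C@@]4(CBr)[C@H]([C@@H]5O[C@]5(C)C=C)C[C@H]([C@@]24O[Si](CC)(CC)CC)[C@]13O | intermediate (not isolated)
29 | (4S,6R,8R,10S,11S,12R,15S,16R) C16 triethylsilyl ether: cis-fused γ-lactone/cyclooctane-3,7-dione (C2=C3 enol), (11S,12R)-vinyl epoxide on C10, CH2Br on C15 | C[C@@H]1C[C@H](C)/C(O)=C2/C(=O)O[C@]4(CBr)[C@@]2(O[Si](CC)(CC)CC)[C@@H](C[C@H]4[C@@H]5O[C@]5(C)C=C)C1=O | intermediate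
30 | tertiary C16 alcohol corresponding to 29 | C[C@@H]1C[C@H](C)/C(O)=C2/C(=O)O[C@]4(CBr)[C@@]2(O)[C@@H](C[C@H]4[C@@H]5O[C@]5(C)C=C)C1=O | intermediate (not isolated)
31 | (4S,6R,8R,10S,11S,12S,15S,16R) bromide: abyssomicin N skeleton lacking the C13–C14 bond (C15–CH2Br; C12 bearing CH3 and CH=CH2; C11–OH) | C[C@@H]1C[C@H](C)/C(O)=C2/C(=O)O[C@]4(CBr)[C@@]2(O[C@@](C)(C=C)[C@@H](O)[C@@H]4C5)[C@@H]5C1=O | intermediate
32 | abyssomicin N (4S,6R,8R,10S,11S,12S,13S,15S,16R) | C[C@@H]1C[C@H](C)/C(O)=C2/C(=O)O[C@]34C[C@H](C)[C@]5(C)O[C@]23[C@@H](C[C@H]4[C@@H]5O)C1=O | target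

**Summary**

Total step count: 19 (steps 1–3 give diene 5, steps 4–5 give triketone ester 11, steps 6–19 are the main line).
Longest linear sequence: 14 steps (12 to 32, steps 6–19).

Steps most likely to fail, with fallbacks:

Step 17. The excited enone may fail to reach the tethered enol ether because the ester prefers the unreactive s-trans conformer, or the cycloaddition may occur across the other dione face, which would invert both methyl-bearing centres relative to the core; C4 and C6 are also epimerisable. The fallback sets out from 22 and comes back at 30, using ionic chemistry only. Anhydride 6 would be opened with methanol under quinidine or quinine control to the half-ester (2R,4S)-5-methoxy-2,4-dimethyl-5-oxopentanoic acid F1, reduced with BH3·SMe2 to methyl (2S,4R)-5-hydroxy-2,4-dimethylpentanoate F2 and oxidised (Swern) to methyl (2S,4R)-2,4-dimethyl-5-oxopentanoate F3. The dianion of 22 (LiN(i-Pr)2, 2.2 equiv) would add to F3 to give the C8 aldol adduct F4 (mixture at C7). Silylation of the secondary hydroxyl (TESCl, imidazole) would give the TES ether F5, and acylation of the tertiary hydroxyl (bromoacetyl bromide, pyridine) the bromoacetate F6. SmI2 (intramolecular Reformatsky reaction) would close the cis-fused hydroxy lactone F7, and its alkoxide–enolate dianion (LiN(SiMe3)2) would undergo Dieckmann closure onto the methyl ester to the eight-membered keto lactone F8. HF·pyridine would give the C7 alcohol F9 and Dess–Martin oxidation the C7 ketone F10, whose C8 centre is epimerisable and expected to settle in the cis-fused arrangement. The Shi epoxidation of step 15 would then deliver 30.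

Step 19. Hydrogen transfer to the C14 radical before cyclisation, 1,2-acyloxy migration of the β-acyloxy radical, or poor facial control at C13 may intervene. The fallback sets out from 31 and comes back at 32. A palladium-catalysed alkyl-Heck-type carbocyclisation of the bromide (Pd(PPh3)4, Et3N, PhCF3, 100 °C, no hydrogen donor) would give the 13-methylene compound F11. Hydroxyl-directed hydrogenation with [Ir(cod)(PCy3)(py)]PF6 under H2 would then be steered by the C11 hydroxyl, which lies on the face between the C10–C11 and C13–C14 bridges, so that hydrogen is delivered to that face and the methyl is placed toward the oxygen bridge.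

Step 10. Opening of the trisubstituted epoxide by the hindered (Z)-dienyl organometallic may be sluggish, and the (Z)-geometry may erode. The fallback sets out from 16 and comes back at 18. The diethylalkynylalane made from but-1-en-3-yne (n-BuLi, then Et2AlCl) would open the epoxide at C10 to the enyne diol F12. Fe(acac)3-catalysed, alkoxide-directed syn-carbomagnesiation with MeMgBr (methyl to the distal alkyne carbon C12, magnesium to C11 in a chelate with the C15 alkoxide) and protonation would then give the (Z)-diene 18.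

Further compounds

F1 | step 17 | (2R,4S)-5-methoxy-2,4-dimethyl-5-oxopentanoic acid | OC(=O)[C@H](C)C[C@H](C)C(=O)OC
F2 | step 17 | methyl (2S,4R)-5-hydroxy-2,4-dimethylpentanoate | OC[C@H](C)C[C@H](C)C(=O)OC
F3 | step 17 | methyl (2S,4R)-2,4-dimethyl-5-oxopentanoate | O=C[C@H](C)C[C@H](C)C(=O)OC
F4 | step 17 | C8 aldol adduct of 22 and F3 (C7 carbinol, mixture at C7) | O=C1[C@H](C(O)[C@H](C)C[C@H](C)C(=O)OC)C[C@@H](/C=C(C)\C=C)[C@@]1(O)CBr
F5 | step 17 | C7 triethylsilyl ether of F4 | O=C1[C@H](C(O[Si](CC)(CC)CC)[C@H](C)C[C@H](C)C(=O)OC)C[C@@H](/C=C(C)\C=C)[C@@]1(O)CBr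
F6 | step 17 | C15 bromoacetate of F5 | O=C1[C@H](C(O[Si](CC)(CC)CC)[C@H](C)C[C@H](C)C(=O)OC)C[C@@H](/C=C(C)\C=C)[C@@]1(OC(=O)CBr)CBr
F7 | step 17 | cis-fused β-hydroxy γ-lactone (C16–OH, C2H2) from F6 | O=C1C[C@]2(O)[C@H](C(O[Si](CC)(CC)CC)[C@H](C)C[C@H](C)C(=O)OC)C[C@@H](/C=C(C)\C=C)[C@]2(CBr)O1
F8 | step 17 | eight-membered β-keto lactone with C7–OSiEt3 and C16–OH | C[C@@H]1C[C@H](C)/C(O)=C2/C(=O)O[C@]4(CBr)[C@@]2(O)[C@@H](C[C@H]4/C=C(C)\C=C)C1O[Si](CC)(CC)CC
F9 | step 17 | C7 alcohol from F8 | C[C@@H]1C[C@H](C)/C(O)=C2/C(=O)O[C@]4(CBr)[C@@]2(O)[C@@H](C[C@H]4/C=C(C)\C=C)C1O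
F10 | step 17 | C7 ketone with (Z)-diene side chain (30 before epoxidation) | C[C@@H]1C[C@H](C)/C(O)=C2/C(=O)O[C@]4(CBr)[C@@]2(O)[C@@H](C[C@H]4/C=C(C)\C=C)C1=O
F11 | step 19 | 13-methylene analogue of abyssomicin N (C13=CH2) | C[C@@H]1C[C@H](C)/C(O)=C2/C(=O)O[C@]34CC(=C)[C@]5(C)O[C@]23[C@@H](C[C@H]4[C@@H]5O)C1=O
F12 | step 10 | (1R,2R,3S)-3-(but-3-en-1-yn-1-yl)-2-[(tert-butyldimethylsilyloxy)methyl]cyclopentane-1,2-diol | O[C@@H]1CC[C@@H](C#CC=C)[C@@]1(O)CO[Si](C)(C)C(C)(C)C
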